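## Retrosynthetic overview

1. The acetate is installed last. The alcohol is cut at the exocyclic olefin into a butenolide hydroxy aldehyde and an (S)-α-phosphono-γ-(2-methylpropenyl)butyrolactone, joined by a Z-selective Horner–Wadsworth–Emmons reaction. The γ-lactone ring and its stereocentre are bought as (S)-5-(hydroxymethyl)butyrolactone.
2. The butenolide comes from an α-silyloxy chloromethyl ketone and phosphonoacetic acid (intramolecular HWE). The ketone comes from an α-hydroxy ester, made from methyl (R)-glycidate and an (E)-alkenyl metal (C2–C3 bond, chain counted from the acetoxy carbon C1); the carbinol stereocentre is bought.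
3. Key bond: C9–C10 and the (E)-C7=C8 olefin are formed by a Johnson–Claisen [3,3]-sigmatropic rearrangement of an isopropenyl carbinol. The (E)-C3=C4 olefin comes from Negishi carboalumination of pent-4-yn-1-ol.
4. Ring order: the γ-lactone ring is bought intact (steps 11–13 only decorate it), the butenolide ring is closed in step 9, and the two halves are joined in step 14.

Assumption: reagents named under "Reagents that add atoms" are bought as such and carry no compound number.

## Route

Step 1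
Reactants: 1 pent-4-yn-1-ol
Product: 3 (4E)-5-iodo-4-methylpent-4-en-1-ol, via alkenylalane 2 (not isolated)
Conditions: Me3Al (3 equiv), Cp2ZrCl2 (0.25 equiv), CH2Cl2, 0 °C to rt; then I2, THF, −30 to 0 °C
Reagents that add atoms: trimethylaluminium C[Al](C)C; iodine [I][I]
Why: Negishi carboalumination adds Me and Al syn across the terminal alkyne with Al on the terminal carbon, and iodinolysis with retention gives the (E)-iodoalkene that becomes the C3=C4 olefin.

Step 2
Reactants: 3 (4E)-5-iodo-4-methylpent-4-en-1-ol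
Product: 4 (4E)-5-iodo-4-methylpent-4-enal
Conditions: Dess–Martin periodinane, CH2Cl2, 0 °C to rt
Reagents that add atoms: none
Why: Dess–Martin oxidation of the primary alcohol stops at the aldehyde and leaves the alkenyl iodide untouched.

Step 3
Reactants: 4 (4E)-5-iodo-4-methylpent-4-enal
Product: 5 (6E)-7-iodo-2,6-dimethylhepta-1,6-dien-3-ol (racemic at C3)
Conditions: CH2=C(Me)MgBr, THF, −78 to 0 °C; aq. NH4Cl
Reagents that add atoms: isopropenylmagnesium bromide CC(=C)[Mg]Br
Why: Grignard 1,2-addition to the aldehyde gives the isopropenyl carbinol for the rearrangement, whose racemic carbinol centre is erased in step 4.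

Step 4
Reactants: 5 (6E)-7-iodo-2,6-dimethylhepta-1,6-dien-3-ol
Product: 7 ethyl (4E,8E)-9-iodo-4,8-dimethylnona-4,8-dienoate, via ketene acetal 6 (not isolated)
Conditions: MeC(OEt)3 (6 equiv), EtCO2H (5 mol %), 140 °C, EtOH distilled off
Reagents that add atoms: triethyl orthoacetate CCOC(C)(OCC)OCC
Why: Johnson–Claisen [3,3]-sigmatropic rearrangement through a chair transition state with the chain pseudo-equatorial forms the C9–C10 bond and the (E)-trisubstituted C7=C8 olefin (E:Z expected about 98:2).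

Step 5
Reactants: 7 ethyl (4E,8E)-9-iodo-4,8-dimethylnona-4,8-dienoate
Product: 8 (4E,8E)-9-iodo-4,8-dimethylnona-4,8-dienal
Conditions: i-Bu2AlH (1.05 equiv), CH2Cl2, −78 °C; Rochelle salt work-up
Reagents that add atoms: none
Why: Low-temperature hydride reduction of the ester stops at the aldehyde because the tetrahedral aluminium hemiacetal survives until work-up.

Step 6
Reactants: 8 (4E,8E)-9-iodo-4,8-dimethylnona-4,8-dienal
Product: 9 (1E,5E)-1-iodo-9,9-dimethoxy-2,6-dimethylnona-1,5-diene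
Conditions: HC(OMe)3, PPTS (cat.), MeOH, rt
Reagents that add atoms: trimethyl orthoformate COC(OC)OC
Why: Acid-catalysed acetalisation masks the aldehyde against the organometallic reagents of steps 7 and 8.

Step 7
Reactants: 9 (1E,5E)-1-iodo-9,9-dimethoxy-2,6-dimethylnona-1,5-diene (1.3 equiv); 10 methyl (2R)-oxirane-2-carboxylate
Product: 14 methyl (2R,4E,8E)-12,12-dimethoxy-5,9-dimethyl-2-[(triethylsilyl)oxy]dodeca-4,8-dienoate, via alkenyllithium 11 (not isolated), via alkenylmagnesium bromide 12 (not isolated), via hydroxy ester alkoxide 13 (not isolated)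
Conditions: t-BuLi (2 equiv), Et2O, −78 °C; MgBr2·OEt2, −78 to −40 °C; CuBr·SMe2 (15 mol %), then 10, THF, −40 °C; then TESCl, imidazole, DMF, 0 °C to rt
Reagents that add atoms: chlorotriethylsilane CC[Si](Cl)(CC)CC
Why: Iodine–lithium exchange with retention of olefin geometry, transmetalation and copper-catalysed SN2 opening of the glycidate at its unsubstituted C3 leave the bought stereocentre untouched as the (R)-carbinol carbon, and the alkoxide is silylated in the same flask.

Step 8
Reactants: 14 methyl (2R,4E,8E)-12,12-dimethoxy-5,9-dimethyl-2-[(triethylsilyl)oxy]dodeca-4,8-dienoate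
Product: 15 (3R,5E,9E)-1-chloro-13,13-dimethoxy-6,10-dimethyl-3-[(triethylsilyl)oxy]trideca-5,9-dien-2-one
Conditions: ICH2Cl, MeLi·LiBr, THF, −78 °C; aq. NH4Cl at −78 °C
Reagents that add atoms: chloroiodomethane ICCl
Why: Chloromethyllithium homologation of the ester adds only once because the tetrahedral adduct survives at −78 °C and collapses to the chloromethyl ketone on quench, and the weakly basic carbenoid does not epimerise the α-silyloxy centre.

Step 9
Reactants: 15 (3R,5E,9E)-1-chloro-13,13-dimethoxy-6,10-dimethyl-3-[(triethylsilyl)oxy]trideca-5,9-dien-2-one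
Product: 17 4-[(1R,3E,7E)-11,11-dimethoxy-4,8-dimethyl-1-[(triethylsilyl)oxy]undeca-3,7-dien-1-yl]furan-2(5H)-one, via keto phosphonoacetate 16 (not isolated)
Conditions: (EtO)2P(O)CH2CO2H, Cs2CO3 (2.5 equiv), MeCN, 0 °C to rt
Reagents that add atoms: diethylphosphonoacetic acid CCOP(=O)(CC(=O)O)OCC
Why: Carboxylate SN2 displacement of the α-chloride followed by intramolecular Horner–Wadsworth–Emmons olefination of the ketone closes the butenolide ring with the carbinol carbon on C4, and the mild base with fast ring closure spares the α-silyloxy stereocentre.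

Step 10
Reactants: 17 4-[(1R,3E,7E)-11,11-dimethoxy-4,8-dimethyl-1-[(triethylsilyl)oxy]undeca-3,7-dien-1-yl]furan-2(5H)-one
Product: 18 (4E,8E,11R)-11-hydroxy-4,8-dimethyl-11-(5-oxo-2,5-dihydrofuran-3-yl)undeca-4,8-dienal
Conditions: TsOH·H2O (cat.), acetone/H2O (10:1), rt
Reagents that add atoms: water O
Why: Aqueous acid hydrolyses the dimethyl acetal and the triethylsilyl ether together without affecting the butenolide, the trisubstituted olefins or the carbinol configuration.

Step 11
Reactants: 19 (5S)-5-(hydroxymethyl)oxolan-2-one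
Product: 20 (2S)-5-oxooxolane-2-carbaldehyde
Conditions: Dess–Martin periodinane, CH2Cl2, 0 °C to rt; filtered and used crude
Reagents that add atoms: none
Why: Dess–Martin oxidation gives the α-acyloxy aldehyde under non-basic conditions, so the bought stereocentre is not epimerised.

Step 12
Reactants: 20 (2S)-5-oxooxolane-2-carbaldehyde
Product: 21 (5S)-5-(2-methylprop-1-en-1-yl)oxolan-2-one
Conditions: i-PrPPh3I, KN(SiMe3)2, THF, 0 °C; then added to 20, −78 to 0 °C
Reagents that add atoms: isopropyltriphenylphosphonium iodide CC(C)[P+](c1ccccc1)(c1ccccc1)c1ccccc1.[I-]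
Why: Wittig olefination with the non-stabilised isopropylidene ylide at low temperature is chemoselective for the aldehyde over the lactone and keeps the stereocentre (no E/Z question arises).

Step 13
Reactants: 21 (5S)-5-(2-methylprop-1-en-1-yl)oxolan-2-one
Product: 23 diethyl [(5S)-5-(2-methylprop-1-en-1-yl)-2-oxooxolan-3-yl]phosphonate (C3 epimers), via enol phosphate 22 (not isolated)
Conditions: LiN(i-Pr)2 (1.1 equiv), THF, −78 °C; ClP(O)(OEt)2, −78 °C to rt; LiN(i-Pr)2 (2.2 equiv), −78 °C to rt; aq. NH4Cl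
Reagents that add atoms: diethyl chlorophosphate CCOP(=O)(Cl)OCC
Why: O-phosphorylation of the lactone enolate followed by base-induced 1,3-phosphoryl migration (vinyl phosphate to phosphonate rearrangement) gives the α-phosphono lactone, whose new C3 centre is irrelevant because it becomes sp2.

Step 14
Reactants: 18 (4E,8E,11R)-11-hydroxy-4,8-dimethyl-11-(5-oxo-2,5-dihydrofuran-3-yl)undeca-4,8-dienal; 23 diethyl [(5S)-5-(2-methylprop-1-en-1-yl)-2-oxooxolan-3-yl]phosphonate (1.3 equiv)
Product: 24 (3Z,5S)-3-[(4E,8E,11R)-11-hydroxy-4,8-dimethyl-11-(5-oxo-2,5-dihydrofuran-3-yl)undeca-4,8-dien-1-ylidene]-5-(2-methylprop-1-en-1-yl)oxolan-2-one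
Conditions: KN(SiMe3)2 (1.0 equiv relative to 23), 18-crown-6, THF, −78 °C; then 18, −78 °C; AcOH quench at −78 °C; chromatographic removal of the minor (E)-isomer
Reagents that add atoms: none
Why: Horner–Wadsworth–Emmons olefination under dissociating kinetic conditions (potassium sequestered by 18-crown-6, cold quench) favours the (Z)-alkylidene lactone with the chain syn to the carbonyl, and neither stereocentre is touched.

Step 15
Reactants: 24 (3Z,5S)-3-[(4E,8E,11R)-11-hydroxy-4,8-dimethyl-11-(5-oxo-2,5-dihydrofuran-3-yl)undeca-4,8-dien-1-ylidene]-5-(2-methylprop-1-en-1-yl)oxolan-2-one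
Product: 25 (1R,3E,7E)-4,8-dimethyl-11-[(3Z,5S)-5-(2-methylprop-1-en-1-yl)-2-oxooxolan-3-ylidene]-1-(5-oxo-2,5-dihydrofuran-3-yl)undeca-3,7-dien-1-yl acetate
Conditions: Ac2O, pyridine, DMAP (cat.), CH2Cl2, 0 °C
Reagents that add atoms: acetic anhydride CC(=O)OC(C)=O
Why: DMAP-catalysed acetylation of the secondary alcohol occurs at oxygen and therefore with retention at the (R)-carbinol carbon.

## Compound list

1 | pent-4-yn-1-ol | C#CCCCO | starting material
2 | [(1E)-5-(dimethylalumanyloxy)-2-methylpent-1-en-1-yl]dimethylalumane | C[Al](C)OCCC/C(C)=C/[Al](C)C | intermediate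
3 | (4E)-5-iodo-4-methylpent-4-en-1-ol | OCCC/C(C)=C/I | intermediate
4 | (4E)-5-iodo-4-methylpent-4-enal | O=CCC/C(C)=C/I | intermediate
5 | (6E)-7-iodo-2,6-dimethylhepta-1,6-dien-3-ol (racemic) | CC(=C)C(O)CC/C(C)=C/I | intermediate
6 | (1E)-5-[(1-ethoxyethenyl)oxy]-1-iodo-2,6-dimethylhepta-1,6-diene | C=C(OCC)OC(CC/C(C)=C/I)C(C)=C | intermediate
7 | ethyl (4E,8E)-9-iodo-4,8-dimethylnona-4,8-dienoate | CCOC(=O)CC/C(C)=C/CC/C(C)=C/I | intermediate
8 | (4E,8E)-9-iodo-4,8-dimethylnona-4,8-dienal | O=CCC/C(C)=C/CC/C(C)=C/I | intermediate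
9 | (1E,5E)-1-iodo-9,9-dimethoxy-2,6-dimethylnona-1,5-diene | COC(OC)CC/C(C)=C/CC/C(C)=C/I | intermediate
10 | methyl (2R)-oxirane-2-carboxylate | COC(=O)[C@H]1CO1 | starting material
11 | [(1E,5E)-9,9-dimethoxy-2,6-dimethylnona-1,5-dien-1-yl]lithium | COC(OC)CC/C(C)=C/CC/C(C)=C/[Li] | intermediate
12 | [(1E,5E)-9,9-dimethoxy-2,6-dimethylnona-1,5-dien-1-yl]magnesium bromide | COC(OC)CC/C(C)=C/CC/C(C)=C/[Mg]Br | intermediate
13 | methyl (2R,4E,8E)-2-hydroxy-12,12-dimethoxy-5,9-dimethyldodeca-4,8-dienoate (present as its bromomagnesium alkoxide) | COC(=O)[C@H](O)C/C=C(\C)CC/C=C(\C)CCC(OC)OC | intermediate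
14 | methyl (2R,4E,8E)-12,12-dimethoxy-5,9-dimethyl-2-[(triethylsilyl)oxy]dodeca-4,8-dienoate | COC(=O)[C@H](O[Si](CC)(CC)CC)C/C=C(\C)CC/C=C(\C)CCC(OC)OC | intermediate
15 | (3R,5E,9E)-1-chloro-13,13-dimethoxy-6,10-dimethyl-3-[(triethylsilyl)oxy]trideca-5,9-dien-2-one | ClCC(=O)[C@H](O[Si](CC)(CC)CC)C/C=C(\C)CC/C=C(\C)CCC(OC)OC | intermediate
16 | (3R,5E,9E)-13,13-dimethoxy-6,10-dimethyl-2-oxo-3-[(triethylsilyl)oxy]trideca-5,9-dien-1-yl (diethoxyphosphoryl)acetate | CCOP(=O)(OCC)CC(=O)OCC(=O)[C@H](O[Si](CC)(CC)CC)C/C=C(\C)CC/C=C(\C)CCC(OC)OC | intermediate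
17 | 4-[(1R,3E,7E)-11,11-dimethoxy-4,8-dimethyl-1-[(triethylsilyl)oxy]undeca-3,7-dien-1-yl]furan-2(5H)-one | O=C1C=C(CO1)[C@H](O[Si](CC)(CC)CC)C/C=C(\C)CC/C=C(\C)CCC(OC)OC | intermediate
18 | (4E,8E,11R)-11-hydroxy-4,8-dimethyl-11-(5-oxo-2,5-dihydrofuran-3-yl)undeca-4,8-dienal | O=C1C=C(CO1)[C@H](O)C/C=C(\C)CC/C=C(\C)CCC=O | intermediate
19 | (5S)-5-(hydroxymethyl)oxolan-2-one | OC[C@@H]1CCC(=O)O1 | starting material
20 | (2S)-5-oxooxolane-2-carbaldehyde | O=C[C@@H]1CCC(=O)O1 | intermediate
21 | (5S)-5-(2-methylprop-1-en-1-yl)oxolan-2-one | CC(C)=C[C@@H]1CCC(=O)O1 | intermediate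
22 | diethyl (5S)-5-(2-methylprop-1-en-1-yl)-4,5-dihydrofuran-2-yl phosphate | CCOP(=O)(OCC)OC1=CC[C@@H](C=C(C)C)O1 | intermediate
23 | diethyl [(5S)-5-(2-methylprop-1-en-1-yl)-2-oxooxolan-3-yl]phosphonate | CCOP(=O)(OCC)C1C[C@@H](C=C(C)C)OC1=O | intermediate
24 | (3Z,5S)-3-[(4E,8E,11R)-11-hydroxy-4,8-dimethyl-11-(5-oxo-2,5-dihydrofuran-3-yl)undeca-4,8-dien-1-ylidene]-5-(2-methylprop-1-en-1-yl)oxolan-2-one | O=C1C=C(CO1)[C@H](O)C/C=C(\C)CC/C=C(\C)CC/C=C2/C[C@@H](C=C(C)C)OC2=O | intermediate
25 | (1R,3E,7E)-4,8-dimethyl-11-[(3Z,5S)-5-(2-methylprop-1-en-1-yl)-2-oxooxolan-3-ylidene]-1-(5-oxo-2,5-dihydrofuran-3-yl)undeca-3,7-dien-1-yl acetate | CC(=O)O[C@H](C/C=C(\C)CC/C=C(\C)CC/C=C1/C[C@@H](C=C(C)C)OC1=O)C1=CC(=O)OC1 | target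

## Step count and risks

Total step count: 15. Longest linear sequence: 12 (steps 1–10, 14, 15).

**Step 7 (glycidate opening).** The alkenyl Grignard may attack the ester carbonyl, bromide may open the epoxide, or the in-flask silylation may be incomplete. The fallback sets out from 9 and 10. Ester 10 is saponified (KOH, EtOH, 0 °C) to potassium (2R)-oxirane-2-carboxylate F1, whose carboxylate cannot be attacked. F1 is opened with 12 (made from 9 as in step 7; CuBr·SMe2 cat., THF, −30 °C) to give (2R,4E,8E)-2-hydroxy-12,12-dimethoxy-5,9-dimethyldodeca-4,8-dienoic acid F2, kept as its salt because of the acetal. MeI/K2CO3/DMF gives ester 13, and TESCl/imidazole brings the material back to the route at 14.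

**Step 8 (chloromethyl ketone).** Double addition, epoxide formation or partial loss of the silyl ether are possible. The fallback sets out from 14. MeNH(OMe)·HCl with i-PrMgCl (THF, −20 °C) gives (2R,4E,8E)-N,12,12-trimethoxy-N,5,9-trimethyl-2-[(triethylsilyl)oxy]dodeca-4,8-dienamide F3. Its chelated adduct with chloromethyllithium (ICH2Cl, MeLi·LiBr, −78 °C) cannot over-add, and the route is rejoined at 15.

**Step 14 (Z-selective olefination).** The target geometry is the less stable one, so the Z:E ratio may be poor and any equilibration gives the (E)-isomer. The fallback sets out from 21. The lithium enolate of 21 (LiN(i-Pr)2, THF, −78 °C) is C-phosphinylated with ClP(OCH2CF3)2 to bis(2,2,2-trifluoroethyl) [(5S)-5-(2-methylprop-1-en-1-yl)-2-oxooxolan-3-yl]phosphonite F4. Oxidation in the flask with t-BuOOH gives bis(2,2,2-trifluoroethyl) [(5S)-5-(2-methylprop-1-en-1-yl)-2-oxooxolan-3-yl]phosphonate F5, a Still–Gennari-type reagent. Condensation of F5 with 18 (KN(SiMe3)2, 18-crown-6, THF, −78 °C) rejoins the route at 24.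

## Further compounds

F1 | step 7 | potassium (2R)-oxirane-2-carboxylate | [K+].[O-]C(=O)[C@H]1CO1
F2 | step 7 | (2R,4E,8E)-2-hydroxy-12,12-dimethoxy-5,9-dimethyldodeca-4,8-dienoic acid | OC(=O)[C@H](O)C/C=C(\C)CC/C=C(\C)CCC(OC)OC
F3 | step 8 | (2R,4E,8E)-N,12,12-trimethoxy-N,5,9-trimethyl-2-[(triethylsilyl)oxy]dodeca-4,8-dienamide | CON(C)C(=O)[C@H](O[Si](CC)(CC)CC)C/C=C(\C)CC/C=C(\C)CCC(OC)OC
F4 | step 14 | bis(2,2,2-trifluoroethyl) [(5S)-5-(2-methylprop-1-en-1-yl)-2-oxooxolan-3-yl]phosphonite | FC(F)(F)COP(OCC(F)(F)F)C1C[C@@H](C=C(C)C)OC1=O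
F5 | step 14 | bis(2,2,2-trifluoroethyl) [(5S)-5-(2-methylprop-1-en-1-yl)-2-oxooxolan-3-yl]phosphonate | FC(F)(F)COP(=O)(OCC(F)(F)F)C1C[C@@H](C=C(C)C)OC1=O
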